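**Retrosynthetic overview**
- Feature: ring B (C5–C6–C7=C8–C9–C10) is a cyclohexene whose C7=C8 bond lies across the ring from the C5–C10 fusion bond, with C6 and the side-chain carbon C9 as its allylic carbons; this is the retron of a [4+2] cycloaddition.
- Disconnections: the C15–O ester (a C32 ω-hydroxy acid built from two C16 pieces), C12–C13 and C13–C16/C14–C15 (acetylide alkylation, carboalumination–formaldehyde), C3–C4 of ring A (tertiary-radical 6-endo closure onto a C1 vinyl ketone), and C5–C6 plus C9–C10 of ring B (Diels–Alder of the diene C6=C7–C8=C9 with di-(−)-menthyl mesaconate, C5=C10).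
- Ring order: ring B first, with C5, C9 and C10 set in one step; ring A second, from the two ester carbons (future C4 and C1); then side chain, acylation and desilylation.

Key step: step 9

Assumption (remark on the chemistry): labdane numbering is used (C17 on C8, C20 on C10), the acyl group is read as 32-hydroxydotriacontanoyl, and the (−)-menthyl esters are assumed to direct the diene to the same π-face as in aluminium-promoted cycloadditions of di-(−)-menthyl fumarate; if the mesaconate methyl group reverses this, (+)-menthol would be used instead. TBS = tert-butyldimethylsilyl, TBDPS = tert-butyldiphenylsilyl.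

**Diene**

Step 1
Reactants: 1 but-3-yn-1-ol
Product: 2 tert-butyl(but-3-yn-1-yloxy)dimethylsilane
Conditions: TBSCl, imidazole, DMF, 0 → 23 °C
Reagents that add atoms: tert-butyldimethylsilyl chloride, CC(C)(C)[Si](C)(C)Cl
Why: Imidazole-promoted silylation of a primary alcohol (silyl ether formation) should proceed cleanly and leave the terminal alkyne untouched.

Step 2
Reactants: 2 tert-butyl(but-3-yn-1-yloxy)dimethylsilane
Product: 4 methyl 5-[(tert-butyldimethylsilyl)oxy]pent-2-ynoate, via lithium acetylide 3 (not isolated)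
Conditions: n-BuLi, THF, −78 °C; ClCO2Me, −78 → 0 °C
Reagents that add atoms: methyl chloroformate, COC(=O)Cl
Why: Deprotonation of the terminal alkyne and C-acylation of the lithium acetylide with a chloroformate (acetylide acylation) should give the ynoate.

Step 3
Reactants: 4 methyl 5-[(tert-butyldimethylsilyl)oxy]pent-2-ynoate
Product: 5 methyl (E)-5-[(tert-butyldimethylsilyl)oxy]-2-(tributylstannyl)pent-2-enoate
Conditions: Bu3SnH, Pd(PPh3)4 (2 mol %), THF, 0 → 23 °C
Reagents that add atoms: tributyltin hydride, CCCC[SnH](CCCC)CCCC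
Why: Palladium-catalysed hydrostannation of a 2-alkynoate is a syn addition that places tin on the α-carbon, so the C9 hydrogen should end cis to tin and the C11 chain trans to it, which fixes the C8=C9 geometry of the diene.

Step 4
Reactants: 5 methyl (E)-5-[(tert-butyldimethylsilyl)oxy]-2-(tributylstannyl)pent-2-enoate
Product: 6 (E)-5-[(tert-butyldimethylsilyl)oxy]-2-(tributylstannyl)pent-2-en-1-ol
Conditions: i-Bu2AlH (2.5 equiv), CH2Cl2, −78 → −20 °C; aqueous Rochelle salt
Reagents that add atoms: none
Why: Hydride reduction of the conjugated ester to the allylic alcohol (1,2-reduction by i-Bu2AlH) should leave the vinylstannane, the silyl ether and the alkene geometry intact.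

Step 5
Reactants: 6 (E)-5-[(tert-butyldimethylsilyl)oxy]-2-(tributylstannyl)pent-2-en-1-ol
Product: 7 (E)-5-[(tert-butyldimethylsilyl)oxy]-1-[(tert-butyldiphenylsilyl)oxy]-2-(tributylstannyl)pent-2-ene
Conditions: TBDPSCl, imidazole, CH2Cl2, 23 °C
Reagents that add atoms: tert-butyldiphenylsilyl chloride, CC(C)(C)[Si](Cl)(c1ccccc1)c1ccccc1
Why: Silylation of the primary allylic alcohol (silyl ether formation) installs the robust C17 protecting group that must outlast the TBS ether.

Step 6
Reactants: 7 (E)-5-[(tert-butyldimethylsilyl)oxy]-1-[(tert-butyldiphenylsilyl)oxy]-2-(tributylstannyl)pent-2-ene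
Product: 8 (E)-5-[(tert-butyldimethylsilyl)oxy]-1-[(tert-butyldiphenylsilyl)oxy]-2-iodopent-2-ene
Conditions: I2, CH2Cl2, 0 °C
Reagents that add atoms: iodine, II
Why: Iododestannylation is an electrophilic ipso substitution that proceeds with retention of alkene geometry.

Step 7
Reactants: 8 (E)-5-[(tert-butyldimethylsilyl)oxy]-1-[(tert-butyldiphenylsilyl)oxy]-2-iodopent-2-ene
Product: 9 (Z)-5-[(tert-butyldimethylsilyl)oxy]-1-[(tert-butyldiphenylsilyl)oxy]-2-vinylpent-2-ene (C11 trans to the vinyl group)
Conditions: CH2=CHSnBu3, PdCl2(MeCN)2 (5 mol %), DMF, 23 °C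
Reagents that add atoms: tributyl(vinyl)stannane, C=C[Sn](CCCC)(CCCC)CCCC
Why: Stille cross-coupling of an alkenyl iodide with a vinylstannane retains the geometry of the iodide and should give the 1,2-disubstituted diene with its C9 substituent outside.

**Dienophile**

Step 8
Reactants: 10 mesaconic acid; 11 (−)-menthol (2.2 equiv in all, one molecule for each carboxyl group)
Product: 12 di-(−)-menthyl mesaconate
Conditions: 11 (2.2 equiv), p-TsOH·H2O (5 mol %), toluene, reflux, Dean–Stark trap
Reagents that add atoms: (−)-menthol (second equivalent of 11), C[C@@H]1CC[C@H]([C@@H](C1)O)C(C)C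
Why: Acid-catalysed (Fischer) esterification of both carboxyl groups, each by one molecule of menthol, with azeotropic removal of two molecules of water should give the diester; the E geometry should hold because mesaconate is the most stable of the methylbutenedioate isomers, and the menthol stereocentres are untouched because the alcohol C–O bond is not broken.

**Key cycloaddition**

Step 9
Reactants: 9 (Z)-5-[(tert-butyldimethylsilyl)oxy]-1-[(tert-butyldiphenylsilyl)oxy]-2-vinylpent-2-ene; 12 di-(−)-menthyl mesaconate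
Product: 13 bis[(1R,2S,5R)-menthyl] (1S,2S,6R)-6-{2-[(tert-butyldimethylsilyl)oxy]ethyl}-5-{[(tert-butyldiphenylsilyl)oxy]methyl}-1-methylcyclohex-4-ene-1,2-dicarboxylate (ring C1 = C10; ring C2 = C5; ring C6 = C9)
Conditions: Et2AlCl (2.2 equiv), 12 (1.2 equiv), toluene, −40 → 0 °C; cold 1 M HCl quench
Reagents that add atoms: none
Why: Et2AlCl binds both ester carbonyls of 12 and lowers its LUMO, so that a concerted but asynchronous [4+2] cycloaddition can run below 0 °C; the closest known type is the aluminium-promoted Diels–Alder reaction of chiral fumarate-type diesters with acyclic dienes. Ring B is closed as the cycloadduct ring by suprafacial formation of C5–C6 and C9–C10, which leaves C7=C8 and the C17 oxygen in place. The relative configuration of C5 and C10 follows stereospecifically from the E geometry of the diester (trans carboxyl carbons, the future trans ring fusion), and their absolute configuration from the two menthyl groups, which are expected to shield one π-face as they do in the fumarate. C9 is set by the Z geometry of C8=C9 in 9 together with the endo position of the C5 ester (C10 methyl endo, C10 ester exo), which places C11 cis to the C10 methyl. The step needs regioselectivity (C6 to C5, C9 to C10), expected because the unsubstituted diene terminus C6 attacks the unmethylated, more electrophilic carbon C5 first; it also needs endo selectivity for the C5 ester and facial selectivity from the auxiliary. All three are predictions for this pair of partners.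

**Ring A**

Step 10
Reactants: 13 di-(−)-menthyl cycloadduct
Product: 15 (−)-menthyl ester in which the C5 ester of 13 has become a C(CH3)2OH group (C4 carbinol; C5, C9, C10 as in 13), via C4 methyl ketone 14 (not isolated)
Conditions: MeLi (3 equiv), THF, −78 → −40 °C; aqueous NH4Cl at −40 °C
Reagents that add atoms: methyllithium (two equivalents add), [Li]C
Why: Double 1,2-addition of an organolithium to an ester should take place at the ester on the tertiary carbon C5, because the C10 ester sits on a quaternary carbon and is far more hindered; C4 carries two methyls, so no stereocentre is made.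

Step 11
Reactants: 15 C4 carbinol C10 menthyl ester
Product: 16 diol with C1 as CH2OH on C10 and C4 as C(CH3)2OH on C5
Conditions: LiAlH4, THF, 0 → 65 °C
Reagents that add atoms: none
Why: LiAlH4 reduction of the hindered ester to the primary alcohol should release the second auxiliary and converge any lactone formed in step 10 to the same diol.

Step 12
Reactants: 16 C1,C4 diol
Product: 18 trans-fused five-membered lactol (C1 hemiacetal carbon bonded through oxygen to C4; anomers), via C1 hydroxy aldehyde 17 (not isolated)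
Conditions: (COCl)2, DMSO, CH2Cl2, −78 °C; Et3N, −78 → 0 °C
Reagents that add atoms: none
Why: Swern oxidation should convert only the primary alcohol, since the tertiary one cannot be oxidised, and the hindered aldehyde is then trapped as the lactol, which also guards it against further oxidation.

Step 13
Reactants: 18 lactol
Product: 19 diol with a C1 allylic alcohol (C1–CH=CH2; both C1 epimers) and the C4 tertiary alcohol
Conditions: CH2=CHMgBr (4 equiv), THF, 0 → 23 °C
Reagents that add atoms: vinylmagnesium bromide, C=C[Mg]Br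
Why: Grignard addition to the ring-opened aldehyde form of the magnesium lactolate should deliver C2 and C3; the C1 epimers need no separation because C1 is oxidised next.

Step 14
Reactants: 19 allylic alcohol diol
Product: 20 C1 vinyl ketone with free C4 tertiary alcohol
Conditions: Dess–Martin periodinane, CH2Cl2, 0 → 23 °C
Reagents that add atoms: none
Why: Dess–Martin oxidation of the secondary allylic alcohol should give the enone while the tertiary alcohol stays untouched.

Step 15
Reactants: 20 hydroxy vinyl ketone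
Product: 21 C4 tert-alkyl methyl oxalate of 20
Conditions: ClCOCO2Me, Et3N, DMAP (10 mol %), CH2Cl2, 0 °C
Reagents that add atoms: methyl chlorooxoacetate, COC(=O)C(=O)Cl
Why: DMAP-catalysed acylation with the highly electrophilic oxalyl half-ester chloride should esterify even a hindered tertiary alcohol at 0 °C.

Step 16
Reactants: 21 tert-alkyl methyl oxalate
Product: 22 caesium tert-alkyl oxalate
Conditions: CsOH·H2O (1.0 equiv), THF–H2O, 0 °C, short contact; concentration
Reagents that add atoms: caesium hydroxide monohydrate, [Cs+].[OH-].O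
Why: Selective saponification of the methyl oxalate terminus by one equivalent of hydroxide is much faster than attack on the tert-alkyl ester or conjugate addition to the enone.

Step 17
Reactants: 22 caesium tert-alkyl oxalate
Product: 25 12-[(tert-butyldimethylsilyl)oxy]-17-[(tert-butyldiphenylsilyl)oxy]-13,14,15,16-tetranor-ent-labd-7-en-1-one, via tertiary C4 radical 23 (not isolated), via cyclised C2 radical 24 (not isolated)
Conditions: Ir[dF(CF3)ppy]2(dtbbpy)PF6 (2 mol %), DME–DMF 3:1, H2O (10 equiv), blue LEDs, 60 °C, 0.02 M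
Reagents that add atoms: none
Why: Photoredox oxidation of the oxalate and loss of two CO2 should give the tertiary C4 radical, whose 6-endo-trig Giese addition to the vinyl ketone terminus C3 closes ring A and is finished by reduction and protonation of the α-keto radical; the trans fusion is already fixed by C5 and C10 and no stereocentre is made.

Step 18
Reactants: 25 ring A C1 ketone
Product: 26 corresponding C1 alcohol (C1 configuration immaterial)
Conditions: LiAlH4, THF, 0 °C
Reagents that add atoms: none
Why: Hydride reduction of the hindered ketone prepares C1 for radical deoxygenation, and both silyl ethers tolerate LiAlH4.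

Step 19
Reactants: 26 C1 alcohol
Product: 28 C1 O-alkyl S-methyl dithiocarbonate (xanthate), via sodium xanthate 27 (not isolated)
Conditions: NaH, imidazole (cat.), THF, 0 → 23 °C; CS2; MeI
Reagents that add atoms: carbon disulfide, S=C=S; iodomethane, CI
Why: Alkoxide addition to CS2 followed by S-methylation (xanthate formation) is the standard activation for Barton–McCombie deoxygenation.

Step 20
Reactants: 28 C1 xanthate
Product: 29 (5R,9S,10R)-12-[(tert-butyldimethylsilyl)oxy]-17-[(tert-butyldiphenylsilyl)oxy]-13,14,15,16-tetranor-ent-labd-7-ene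
Conditions: Bu3SnH, AIBN (cat.), toluene, 110 °C
Reagents that add atoms: none
Why: Barton–McCombie deoxygenation should proceed by stannyl radical addition to C=S, β-scission to the secondary C1 radical and hydrogen transfer from Bu3SnH, giving the C1 methylene.

**Side chain**

Step 21
Reactants: 29 bis-silyl ether
Product: 30 17-[(tert-butyldiphenylsilyl)oxy]-13,14,15,16-tetranor-ent-labd-7-en-12-ol
Conditions: PPTS (cat.), EtOH, 40 °C
Reagents that add atoms: none
Why: Acid-catalysed ethanolysis (selective desilylation) should cleave the primary TBS ether much faster than the bulkier TBDPS ether.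

Step 22
Reactants: 30 C12 alcohol
Product: 31 12-iodo-17-[(tert-butyldiphenylsilyl)oxy]-13,14,15,16-tetranor-ent-labd-7-ene
Conditions: I2, PPh3, imidazole, CH2Cl2, 0 → 23 °C
Reagents that add atoms: iodine, II
Why: Appel-type iodination converts the primary alcohol to the iodide through an alkoxyphosphonium ion and SN2 displacement.

Step 23
Reactants: 31 C12 iodide
Product: 32 17-[(tert-butyldiphenylsilyl)oxy]-15,16-dinor-ent-labd-7-en-13-yne
Conditions: LiC≡CH·H2NCH2CH2NH2, DMSO, 15 → 23 °C
Reagents that add atoms: lithium acetylide (ethylenediamine complex), [Li]C#C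
Why: SN2 alkylation of lithium acetylide by an unhindered primary iodide in DMSO should form C12–C13 and give the terminal alkyne directly.

Step 24
Reactants: 32 terminal alkyne
Product: 35 (13E)-17-[(tert-butyldiphenylsilyl)oxy]-ent-labda-7,13-dien-15-ol, via alkenyldimethylalane 33 (not isolated), via lithium alkenylalanate 34 (not isolated)
Conditions: Me3Al (2.5 equiv), Cp2ZrCl2 (0.25 equiv), CH2Cl2, 0 → 23 °C; volatiles removed; n-BuLi, THF, −78 °C; (CH2O)n, −78 → 23 °C
Reagents that add atoms: trimethylaluminium, C[Al](C)C; paraformaldehyde (formaldehyde unit), C=O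
Why: Zirconium-catalysed (Negishi) carboalumination adds methyl and aluminium syn across the terminal alkyne with methyl on C13, and the alanate then adds to formaldehyde with retention, so the 13E geometry is set by the syn addition.

**C32 acid**

Step 25
Reactants: 36 hexadecane-1,16-diol
Product: 37 16-[(tert-butyldiphenylsilyl)oxy]hexadecan-1-ol
Conditions: TBDPSCl (1 equiv), imidazole, 36 (3 equiv), THF–DMF, 40 °C
Reagents that add atoms: tert-butyldiphenylsilyl chloride, CC(C)(C)[Si](Cl)(c1ccccc1)c1ccccc1
Why: Statistical monosilylation of a symmetrical diol used in excess (silyl ether formation) should favour the mono-ether, and unreacted diol can be recovered.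

Step 26
Reactants: 37 16-[(tert-butyldiphenylsilyl)oxy]hexadecan-1-ol
Product: 38 16-[(tert-butyldiphenylsilyl)oxy]hexadecanal
Conditions: TEMPO (10 mol %), PhI(OAc)2, CH2Cl2, 23 °C
Reagents that add atoms: none
Why: Oxoammonium (TEMPO) oxidation of a primary alcohol should stop cleanly at the aldehyde.

Step 27
Reactants: 39 16-bromohexadecanoic acid
Product: 40 (15-carboxypentadecyl)triphenylphosphonium bromide
Conditions: PPh3, MeCN, reflux
Reagents that add atoms: triphenylphosphine, c1ccc(cc1)P(c1ccccc1)c1ccccc1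
Why: SN2 quaternisation of triphenylphosphine by the primary bromide gives the Wittig salt.

Step 28
Reactants: 40 (15-carboxypentadecyl)triphenylphosphonium bromide; 38 16-[(tert-butyldiphenylsilyl)oxy]hexadecanal
Product: 42 (Z)-32-[(tert-butyldiphenylsilyl)oxy]dotriacont-16-enoic acid, via sodium carboxylate ylide 41 (not isolated)
Conditions: NaN(SiMe3)2 (2.1 equiv), THF, 0 °C; 38, −78 → 23 °C; 1 M HCl
Reagents that add atoms: none
Why: Wittig olefination with the non-stabilised ylide of an ω-carboxyalkylphosphonium salt joins the two C16 halves; the alkene geometry is immaterial because the bond is hydrogenated next.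

Step 29
Reactants: 42 (Z)-32-[(tert-butyldiphenylsilyl)oxy]dotriacont-16-enoic acid
Product: 43 32-[(tert-butyldiphenylsilyl)oxy]dotriacontanoic acid
Conditions: H2 (1 atm), Pd/C (10 wt % palladium on carbon), EtOAc–THF, 40 °C
Reagents that add atoms: none
Why: Heterogeneous catalytic hydrogenation should saturate the disubstituted alkene without touching the silyl ether or the acid.

**Union and release**

Step 30
Reactants: 35 (13E)-17-[(tert-butyldiphenylsilyl)oxy]-ent-labda-7,13-dien-15-ol; 43 32-[(tert-butyldiphenylsilyl)oxy]dotriacontanoic acid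
Product: 44 (13E)-17-[(tert-butyldiphenylsilyl)oxy]-ent-labda-7,13-dien-15-yl 32-[(tert-butyldiphenylsilyl)oxy]dotriacontanoate
Conditions: EDC·HCl, DMAP, CH2Cl2, 23 °C
Reagents that add atoms: none
Why: Carbodiimide/DMAP (Steglich) esterification should acylate the unhindered primary allylic alcohol under neutral conditions that do not ionise the allylic C15–O bond.

Step 31
Reactants: 44 bis-silylated ester
Product: 45 (5R,9S,10R,13E)-17-hydroxy-ent-labda-7,13-dien-15-yl 32-hydroxydotriacontanoate
Conditions: HF·pyridine, pyridine, THF, 0 → 23 °C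
Reagents that add atoms: none
Why: Buffered fluoride-mediated desilylation should cleave both primary TBDPS ethers while leaving the allylic ester and both alkenes intact.

**Compound list**
1 | but-3-yn-1-ol | C#CCCO | starting material
2 | tert-butyl(but-3-yn-1-yloxy)dimethylsilane | C#CCCO[Si](C)(C)C(C)(C)C | intermediate
3 | lithium acetylide of 2 | [Li]C#CCCO[Si](C)(C)C(C)(C)C | intermediate
4 | methyl 5-[(tert-butyldimethylsilyl)oxy]pent-2-ynoate | COC(=O)C#CCCO[Si](C)(C)C(C)(C)C | intermediate
5 | methyl (E)-5-[(tert-butyldimethylsilyl)oxy]-2-(tributylstannyl)pent-2-enoate | CCCC[Sn](CCCC)(CCCC)/C(C(=O)OC)=C/CCO[Si](C)(C)C(C)(C)C | intermediate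
6 | (E)-5-[(tert-butyldimethylsilyl)oxy]-2-(tributylstannyl)pent-2-en-1-ol | CCCC[Sn](CCCC)(CCCC)/C(CO)=C/CCO[Si](C)(C)C(C)(C)C | intermediate
7 | (E)-5-[(tert-butyldimethylsilyl)oxy]-1-[(tert-butyldiphenylsilyl)oxy]-2-(tributylstannyl)pent-2-ene | CCCC[Sn](CCCC)(CCCC)/C(CO[Si](c1ccccc1)(c1ccccc1)C(C)(C)C)=C/CCO[Si](C)(C)C(C)(C)C | intermediate
8 | (E)-5-[(tert-butyldimethylsilyl)oxy]-1-[(tert-butyldiphenylsilyl)oxy]-2-iodopent-2-ene | I/C(CO[Si](c1ccccc1)(c1ccccc1)C(C)(C)C)=C/CCO[Si](C)(C)C(C)(C)C | intermediate
9 | (Z)-5-[(tert-butyldimethylsilyl)oxy]-1-[(tert-butyldiphenylsilyl)oxy]-2-vinylpent-2-ene | C=C/C(CO[Si](c1ccccc1)(c1ccccc1)C(C)(C)C)=C/CCO[Si](C)(C)C(C)(C)C | intermediate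
10 | mesaconic acid | C/C(=C\C(=O)O)C(=O)O | starting material
11 | (−)-menthol, (1R,2S,5R) | C[C@@H]1CC[C@H]([C@@H](C1)O)C(C)C | starting material
12 | di-(−)-menthyl mesaconate | C/C(=C\C(=O)O[C@@H]1C[C@H](C)CC[C@H]1C(C)C)C(=O)O[C@@H]1C[C@H](C)CC[C@H]1C(C)C | intermediate
13 | bis[(1R,2S,5R)-menthyl] (1S,2S,6R)-6-{2-[(tert-butyldimethylsilyl)oxy]ethyl}-5-{[(tert-butyldiphenylsilyl)oxy]methyl}-1-methylcyclohex-4-ene-1,2-dicarboxylate | CC(C)(C)[Si](C)(C)OCC[C@@H]1C(CO[Si](c2ccccc2)(c2ccccc2)C(C)(C)C)=CC[C@H](C(=O)O[C@@H]2C[C@H](C)CC[C@H]2C(C)C)[C@@]1(C)C(=O)O[C@@H]1C[C@H](C)CC[C@H]1C(C)C | intermediate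
14 | C4 methyl ketone (acetyl on C5), C10 menthyl ester, ring as in 13 | CC(C)(C)[Si](C)(C)OCC[C@@H]1C(CO[Si](c2ccccc2)(c2ccccc2)C(C)(C)C)=CC[C@H](C(C)=O)[C@@]1(C)C(=O)O[C@@H]1C[C@H](C)CC[C@H]1C(C)C | intermediate
15 | C4 carbinol (2-hydroxypropan-2-yl on C5), C10 menthyl ester, ring as in 13 | CC(C)(C)[Si](C)(C)OCC[C@@H]1C(CO[Si](c2ccccc2)(c2ccccc2)C(C)(C)C)=CC[C@H](C(C)(C)O)[C@@]1(C)C(=O)O[C@@H]1C[C@H](C)CC[C@H]1C(C)C | intermediate
16 | diol: C10–CH2OH (C1) and C5–C(CH3)2OH (C4), ring as in 13 | CC(C)(C)[Si](C)(C)OCC[C@@H]1C(CO[Si](c2ccccc2)(c2ccccc2)C(C)(C)C)=CC[C@H](C(C)(C)O)[C@@]1(C)CO | intermediate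
17 | C1 aldehyde with free C4 tertiary alcohol | CC(C)(C)[Si](C)(C)OCC[C@@H]1C(CO[Si](c2ccccc2)(c2ccccc2)C(C)(C)C)=CC[C@H](C(C)(C)O)[C@@]1(C)C=O | intermediate
18 | trans-fused lactol (C1 hemiacetal, O bridge to C4; anomers) | CC(C)(C)[Si](C)(C)OCC[C@@H]1C(CO[Si](c2ccccc2)(c2ccccc2)C(C)(C)C)=CC[C@@H]2C(C)(C)OC(O)[C@@]12C | intermediate
19 | C1 allylic alcohol (C1 epimers) with C4 tertiary alcohol | CC(C)(C)[Si](C)(C)OCC[C@@H]1C(CO[Si](c2ccccc2)(c2ccccc2)C(C)(C)C)=CC[C@H](C(C)(C)O)[C@@]1(C)C(O)C=C | intermediate
20 | C1 vinyl ketone with C4 tertiary alcohol | CC(C)(C)[Si](C)(C)OCC[C@@H]1C(CO[Si](c2ccccc2)(c2ccccc2)C(C)(C)C)=CC[C@H](C(C)(C)O)[C@@]1(C)C(=O)C=C | intermediate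
21 | C4 tert-alkyl methyl oxalate of 20 | CC(C)(C)[Si](C)(C)OCC[C@@H]1C(CO[Si](c2ccccc2)(c2ccccc2)C(C)(C)C)=CC[C@H](C(C)(C)OC(=O)C(=O)OC)[C@@]1(C)C(=O)C=C | intermediate
22 | caesium C4 tert-alkyl oxalate | CC(C)(C)[Si](C)(C)OCC[C@@H]1C(CO[Si](c2ccccc2)(c2ccccc2)C(C)(C)C)=CC[C@H](C(C)(C)OC(=O)C(=O)[O-])[C@@]1(C)C(=O)C=C.[Cs+] | intermediate
23 | tertiary C4 radical | CC(C)(C)[Si](C)(C)OCC[C@@H]1C(CO[Si](c2ccccc2)(c2ccccc2)C(C)(C)C)=CC[C@H]([C](C)C)[C@@]1(C)C(=O)C=C | intermediate
24 | cyclised C2 (α-keto) radical | CC(C)(C)[Si](C)(C)OCC[C@@H]1C(CO[Si](c2ccccc2)(c2ccccc2)C(C)(C)C)=CC[C@@H]2C(C)(C)C[CH]C(=O)[C@@]12C | intermediate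
25 | 12-[(tert-butyldimethylsilyl)oxy]-17-[(tert-butyldiphenylsilyl)oxy]-13,14,15,16-tetranor-ent-labd-7-en-1-one | CC(C)(C)[Si](C)(C)OCC[C@@H]1C(CO[Si](c2ccccc2)(c2ccccc2)C(C)(C)C)=CC[C@@H]2C(C)(C)CCC(=O)[C@@]12C | intermediate
26 | corresponding 1-ol (C1 epimers) | CC(C)(C)[Si](C)(C)OCC[C@@H]1C(CO[Si](c2ccccc2)(c2ccccc2)C(C)(C)C)=CC[C@@H]2C(C)(C)CCC(O)[C@@]12C | intermediate
27 | sodium C1 xanthate | CC(C)(C)[Si](C)(C)OCC[C@@H]1C(CO[Si](c2ccccc2)(c2ccccc2)C(C)(C)C)=CC[C@@H]2C(C)(C)CCC(OC(=S)[S-])[C@@]12C.[Na+] | intermediate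
28 | C1 O-alkyl S-methyl dithiocarbonate | CC(C)(C)[Si](C)(C)OCC[C@@H]1C(CO[Si](c2ccccc2)(c2ccccc2)C(C)(C)C)=CC[C@@H]2C(C)(C)CCC(OC(=S)SC)[C@@]12C | intermediate
29 | (5R,9S,10R)-12-[(tert-butyldimethylsilyl)oxy]-17-[(tert-butyldiphenylsilyl)oxy]-13,14,15,16-tetranor-ent-labd-7-ene | CC(C)(C)[Si](C)(C)OCC[C@@H]1C(CO[Si](c2ccccc2)(c2ccccc2)C(C)(C)C)=CC[C@@H]2C(C)(C)CCC[C@@]12C | intermediate
30 | 17-[(tert-butyldiphenylsilyl)oxy]-13,14,15,16-tetranor-ent-labd-7-en-12-ol | OCC[C@@H]1C(CO[Si](c2ccccc2)(c2ccccc2)C(C)(C)C)=CC[C@@H]2C(C)(C)CCC[C@@]12C | intermediate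
31 | 12-iodo-17-[(tert-butyldiphenylsilyl)oxy]-13,14,15,16-tetranor-ent-labd-7-ene | ICC[C@@H]1C(CO[Si](c2ccccc2)(c2ccccc2)C(C)(C)C)=CC[C@@H]2C(C)(C)CCC[C@@]12C | intermediate
32 | 17-[(tert-butyldiphenylsilyl)oxy]-15,16-dinor-ent-labd-7-en-13-yne | C#CCC[C@@H]1C(CO[Si](c2ccccc2)(c2ccccc2)C(C)(C)C)=CC[C@@H]2C(C)(C)CCC[C@@]12C | intermediate
33 | (E)-C14 alkenyldimethylalane (methyl on C13 cis to Al) | C/C(=C\[Al](C)C)CC[C@@H]1C(CO[Si](c2ccccc2)(c2ccccc2)C(C)(C)C)=CC[C@@H]2C(C)(C)CCC[C@@]12C | intermediate
34 | lithium butyl(alkenyl)dimethylalanate | C/C(=C\[Al-](C)(C)CCCC)CC[C@@H]1C(CO[Si](c2ccccc2)(c2ccccc2)C(C)(C)C)=CC[C@@H]2C(C)(C)CCC[C@@]12C.[Li+] | intermediate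
35 | (13E)-17-[(tert-butyldiphenylsilyl)oxy]-ent-labda-7,13-dien-15-ol | C/C(=C\CO)CC[C@@H]1C(CO[Si](c2ccccc2)(c2ccccc2)C(C)(C)C)=CC[C@@H]2C(C)(C)CCC[C@@]12C | intermediate
36 | hexadecane-1,16-diol | OCCCCCCCCCCCCCCCCO | starting material
37 | 16-[(tert-butyldiphenylsilyl)oxy]hexadecan-1-ol | OCCCCCCCCCCCCCCCCO[Si](c1ccccc1)(c1ccccc1)C(C)(C)C | intermediate
38 | 16-[(tert-butyldiphenylsilyl)oxy]hexadecanal | O=CCCCCCCCCCCCCCCCO[Si](c1ccccc1)(c1ccccc1)C(C)(C)C | intermediate
39 | 16-bromohexadecanoic acid | OC(=O)CCCCCCCCCCCCCCCBr | starting material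
40 | (15-carboxypentadecyl)triphenylphosphonium bromide | OC(=O)CCCCCCCCCCCCCCC[P+](c1ccccc1)(c1ccccc1)c1ccccc1.[Br-] | intermediate
41 | sodium 16-(triphenylphosphoranylidene)hexadecanoate | [Na+].[O-]C(=O)CCCCCCCCCCCCCCC=P(c1ccccc1)(c1ccccc1)c1ccccc1 | intermediate
42 | (Z)-32-[(tert-butyldiphenylsilyl)oxy]dotriacont-16-enoic acid | OC(=O)CCCCCCCCCCCCCC/C=C\CCCCCCCCCCCCCCCO[Si](c1ccccc1)(c1ccccc1)C(C)(C)C | intermediate
43 | 32-[(tert-butyldiphenylsilyl)oxy]dotriacontanoic acid | OC(=O)CCCCCCCCCCCCCCCCCCCCCCCCCCCCCCCO[Si](c1ccccc1)(c1ccccc1)C(C)(C)C | intermediate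
44 | (13E)-17-[(tert-butyldiphenylsilyl)oxy]-ent-labda-7,13-dien-15-yl 32-[(tert-butyldiphenylsilyl)oxy]dotriacontanoate | C/C(=C\COC(=O)CCCCCCCCCCCCCCCCCCCCCCCCCCCCCCCO[Si](c1ccccc1)(c1ccccc1)C(C)(C)C)CC[C@@H]1C(CO[Si](c2ccccc2)(c2ccccc2)C(C)(C)C)=CC[C@@H]2C(C)(C)CCC[C@@]12C | intermediate
45 | (5R,9S,10R,13E)-17-hydroxy-ent-labda-7,13-dien-15-yl 32-hydroxydotriacontanoate | C/C(=C\COC(=O)CCCCCCCCCCCCCCCCCCCCCCCCCCCCCCCO)CC[C@@H]1C(CO)=CC[C@@H]2C(C)(C)CCC[C@@]12C | target

**Step count**
Total: 31 steps. Longest linear sequence: 25 steps (steps 1–7, 9–24, 30 and 31).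

**Steps most likely to fail**

Step 9 (cycloaddition). The doubly hindered, trisubstituted diester may react too slowly, so that Lewis-acid-induced decomposition of the diene competes. Facial discrimination may also be poor, because the C5 ester, which lies cis to the methyl group, need not adopt the conformation that makes the two menthyl groups cooperate in the fumarate. The fallback replaces auxiliary control by a racemic cycloaddition and a resolution; it sets out from 9 and 10 and comes back at 16. Mesaconic acid 10 would be esterified with methanol (H2SO4, reflux) to dimethyl mesaconate F1, a smaller and more reactive dienophile. Cycloaddition of F1 with 9 (Et2AlCl in CH2Cl2, or toluene at 130 °C in a sealed tube) should give the racemic dimethyl cycloadduct F2. Addition of MeLi at −78 °C to the C5 ester would give the racemic C4 carbinol methyl ester F3, and LiAlH4 reduction would give racemic diol. Preparative chromatography on a chiral stationary phase (cellulose tris(3,5-dimethylphenylcarbamate) type) would then separate 16 from the enantiomer of 16 F4, and the route continues from 16.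

Step 17 (radical closure of ring A). The 6-endo addition may be slower than hydrogen abstraction or elimination at the tertiary centre, and the vinyl ketone may oligomerise or suffer hydroxide attack while the caesium salt is made in step 16. The fallback generates the same C4 radical by hydrogen-atom transfer to an alkene; it sets out from 20 and comes back at 25. Dehydration of 20 with Burgess reagent (toluene, 50 °C) should give the isopropenyl vinyl ketone F5, separated from any tetrasubstituted alkene isomer. Treating F5 with Fe(acac)3 and PhSiH3 in EtOH–ethylene glycol at 60 °C (iron-hydride reductive olefin–enone coupling, intramolecular) would transfer a hydrogen atom to the 1,1-disubstituted alkene and close the tertiary radical onto the enone to give 25.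

Step 10 (differentiation of the two esters). Discrimination between the two menthyl esters may be incomplete, the C4 alkoxide may close onto the C10 ester and the resulting lactone may take up more MeLi, or C5 may epimerise through enolisation. The fallback differentiates the two carbons by steric control in an oxidation; it sets out from 13 and comes back at 16. LiAlH4 reduction of both esters of 13 would give the bis(hydroxymethyl) diol F6 with recovery of both auxiliaries. TEMPO/PhI(OAc)2 oxidation attacks the less hindered C5–CH2OH first and should carry the resulting lactol on to the trans-fused lactone F7 (carbonyl at C4, C1 as the O-bearing methylene). Excess MeLi at −78 °C would open the lactone by double addition to give 16.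

**Further compounds**
F1 | step 9 | dimethyl mesaconate | C/C(=C\C(=O)OC)C(=O)OC
F2 | step 9 | racemic dimethyl cycloadduct (relative configuration as in 13; one enantiomer drawn) | CC(C)(C)[Si](C)(C)OCC[C@@H]1C(CO[Si](c2ccccc2)(c2ccccc2)C(C)(C)C)=CC[C@H](C(=O)OC)[C@@]1(C)C(=O)OC
F3 | step 9 | racemic C4 carbinol methyl ester (one enantiomer drawn) | CC(C)(C)[Si](C)(C)OCC[C@@H]1C(CO[Si](c2ccccc2)(c2ccccc2)C(C)(C)C)=CC[C@H](C(C)(C)O)[C@@]1(C)C(=O)OC
F4 | step 9 | enantiomer of 16 | CC(C)(C)[Si](C)(C)OCC[C@H]1C(CO[Si](c2ccccc2)(c2ccccc2)C(C)(C)C)=CC[C@@H](C(C)(C)O)[C@]1(C)CO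
F5 | step 17 | isopropenyl vinyl ketone | CC(C)(C)[Si](C)(C)OCC[C@@H]1C(CO[Si](c2ccccc2)(c2ccccc2)C(C)(C)C)=CC[C@H](C(C)=C)[C@@]1(C)C(=O)C=C
F6 | step 10 | bis(hydroxymethyl) diol (C1 and C4 both CH2OH) | CC(C)(C)[Si](C)(C)OCC[C@@H]1C(CO[Si](c2ccccc2)(c2ccccc2)C(C)(C)C)=CC[C@H](CO)[C@@]1(C)CO
F7 | step 10 | trans-fused lactone (C4 carbonyl, C1 methylene on oxygen) | CC(C)(C)[Si](C)(C)OCC[C@@H]1C(CO[Si](c2ccccc2)(c2ccccc2)C(C)(C)C)=CC[C@@H]2C(=O)OC[C@@]12C
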